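**Earlier runs.** In the zeta run after 4.00 min, left-handed product and left-handed substrate still add up to 49.7% of the two substrates charged together, so within the scatter what leaves the left-handed substrate appears as that product.

| flask | left-handed substrate | right-handed substrate | partner | protic impurity | free catalyst | remark |
|---|---|---|---|---|---|---|
| theta | 0.48 M | 0.48 M | 0.14 M | 0.024 M | 5.8 mM | run made earlier |
| alpha | 0.48 M | 0.48 M | 0.22 M | 0.024 M | 5.8 mM | run made earlier |
| zeta | 0.24 M | 0.24 M | 0.288 M | 0.024 M | 5.8 mM | run made earlier |
| flask | 0.48 M | 0.48 M | 0.288 M | 0.0240 M | 5.8 mM |  |

- theta (time / min: left-handed product / %, left-handed substrate / %): 0.667: 1.2, 48.8; 1.33: 3.3, 47.6; 2.00: 4.0, 45.9; 2.50: 4.8, 45.6; 3.00: 4.5, 45.9; 4.00: 5.6, 44.5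
- alpha (time / min: left-handed product / %, left-handed substrate / %): 0.250: 0.8, 48.6; 0.833: 3.3, 47.1; 1.33: 4.0, 45.5; 2.00: 6.3, 43.6; 3.00: 7.2, 43.4; 4.00: 9.4, 41.4
- zeta (time / min: left-handed product / %, left-handed substrate / %): 0.333: 2.5, 48.0; 1.00: 3.9, 45.6; 2.00: 7.9, 41.7; 3.00: 10.0, 39.1; 4.00: 12.5, 37.2

(standard deviation of a reading: 0.5 percentage points)

- free catalyst is single-handed; left-handed substrate and right-handed substrate are mirror images of each other, charged as a racemate, each of them at the stated concentration
- no earlier run changes the charge of free catalyst; that part of a forecast is a guess

- apparent order in partner when 10% of the left-handed substrate and right-handed substrate together are converted (percent change of the rate of making left-handed product for one percent more partner charged)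
- apparent order in free catalyst when 10% of the left-handed substrate and right-handed substrate together are converted (percent change of the rate of making left-handed product for one percent more free catalyst charged)
- factor on the rate of making left-handed product when 10% of the left-handed substrate and right-handed substrate together are converted if partner is charged twice over

**Fastest rung.** We assume that protic impurity takes partner mole for mole, early in the run, so in our reckoning it is a plain subtraction of 0.0240 M from the partner charge.

**Middle rung.** We count one partner for each product. After the impurity this leaves 0.264 M of partner in the flask against 0.48 M of left-handed substrate, so partner is the limiting reagent. At 4.00 min, product in the alpha run over product in the theta run reads 1.68, and their partner charges less impurity stand at 1.69. We therefore read the rate as first order in partner.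

**Slowest rung.** The theta run gains 1.6 percentage points between 2.00 min and 4.00 min, against 4.0% before, a ratio of 0.400. Yet by our count 66.9% of the partner that the impurity leaves in the theta run still stands at 2.00 min. We take this extra slowing as a brake that follows product made, not the clock, so that we count it alike at a fixed conversion.

**Partner left.** At a fixed conversion, here the mark of 10% of the two substrates together, and with the substrate charge held, we then count product and substrate alike, and partner differs between charges. We carry c(partner) at the mark, the charge less impurity less product: 0.168 M. The order in charged partner is the charge over this amount, 1.71. Charging twice the partner leaves 0.456 M, so the rate factor is 2.71. No run changes the catalyst charge, so we give no number for it.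

**The result.** The forecast, which differs from our reckoning, gives 1.45, 1 and 2.25, noting “Catalyst order was never tested”. The flask gives 1.7, 1.3 and 2.73.

    partner + protic impurity → quenched reagent (k = 0.151 L mol⁻¹ s⁻¹)
    partner + free catalyst + left-handed substrate → free catalyst + left-handed product (k = 1.10 L² mol⁻² s⁻¹)
    partner + free catalyst → spent catalyst (k = 0.00651 L mol⁻¹ s⁻¹)
    partner + free catalyst + right-handed substrate → free catalyst + right-handed product (k = 0.0111 L² mol⁻² s⁻¹)

**Partner's uses.** In the flask, making left-handed product uses partner at 0.85 times the rate of the quenching at the start, and 22 times at 1.67 min. Protic impurity stands at 0.689% of its charge by 2.50 min, before the mark at 3.09 min, so nearly all of it has gone to quenched reagent, as 0.168 M counts. For a flask charged with twice the partner, the logarithms of partner after the impurity over partner at the mark give a factor of 0.423 on the time to the mark, and the simulated run with that charge gives 0.420.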